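The synthesis rests on cutting the 3(2H)-furanone ring (O–C10–C1(=O)–C2H=C3, germacrane numbering), the oxygen bridge of the ten-membered carbocycle, into a two-atom C3=O unit and a three-carbon C10–C1–C2 oxyallyl unit. The key step exploits two features: C3 and the ring oxygen are the carbonyl group of an N,N-dimethylacrylamide, and quaternary C10 is the tertiary end of a 2-siloxyallyl cation. One intramolecular (3+2) cyclocoupling forms O–C10 and C2–C3, closes furanone and carbocycle, sets C10 and, after loss of dimethylamine, gives the enone. The precursor is a monocyclic trans-α-methylene-γ-butyrolactone with a tertiary α-chloro methyl ketone arm and an acrylamide arm.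

Key step: step 15

Remark on the chemistry: the but-2-en-2-yl unit is used as an E/Z mixture, and the acetal carbon of 13, C1/C10 of 20, C10 of 21–23 and C3 of 24 are epimer mixtures. This is assumed harmless because all of these elements are erased later, so the SMILES leave them open. Positions follow germacrane numbering: C1 ketone, C2 =CH, C3 O-bearing sp2 carbon, C4 with C15 methylene, C5 carbinol, C6 angelate carbon, C7, C8 lactone CH–O, C9 CH2, C10 quaternary carbon with C14 methyl, C11–C13 methylene lactone.

Step 1
Reactants: 1 (S)-epichlorohydrin; 2 but-2-en-2-ylmagnesium bromide (E/Z mixture)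
Product: 4 (2S)-2-(2-methylbut-2-en-1-yl)oxirane, via chlorohydrin 3 (not isolated)
Conditions: CuI (10 mol %), THF, −40 to 0 °C; then 3 M aq. NaOH, rt
Reagents that add atoms: none
Why: Copper-catalysed Grignard opening of the oxirane at its CH2 terminus and Williamson-type closure of chlorohydrin 3 shift the epoxide by one carbon without breaking the C–O bond of the stereocentre, so that C8 (S) is taken unchanged from the chiral pool.

Step 2
Reactants: 4 (2S)-2-(2-methylbut-2-en-1-yl)oxirane
Product: 5 (3S)-5-methylhepta-1,5-dien-3-ol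
Conditions: Me3SI (3 equiv), n-BuLi (2.9 equiv), THF, −10 °C to rt
Reagents that add atoms: trimethylsulfonium iodide, C[S+](C)C.[I-]
Why: Epoxide-to-allylic-alcohol homologation with excess dimethylsulfonium methylide (Corey–Chaykovsky ylide) proceeds by attack at the terminal carbon and ylide-induced elimination of dimethyl sulfide, which adds the vinyl CH2 and leaves C8 untouched.

Step 3
Reactants: 5 (3S)-5-methylhepta-1,5-dien-3-ol; 6 2-(bromomethyl)acrylic acid
Product: 7 (3S)-5-methylhepta-1,5-dien-3-yl 2-(bromomethyl)acrylate
Conditions: N,N'-diisopropylcarbodiimide, DMAP (5 mol %), CH2Cl2, 0 °C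
Reagents that add atoms: none
Why: Steglich esterification acylates the carbinol oxygen with retention at C8, and the low DMAP loading at 0 °C should keep attack of the amine on the allylic bromide in check.

Step 4
Reactants: 7 (3S)-5-methylhepta-1,5-dien-3-yl 2-(bromomethyl)acrylate
Product: 8 (5S)-3-(bromomethyl)-5-(2-methylbut-2-en-1-yl)furan-2(5H)-one
Conditions: second-generation Grubbs catalyst (5 mol %), CH2Cl2 (10 mM), reflux
Reagents that add atoms: none
Why: Ring-closing metathesis joins the vinyl group and the acrylate methylene to the five-membered butenolide (C7=C11), whereas the trisubstituted side-chain alkene could only close a cyclobutene or a tetrasubstituted six-membered ring and should remain a spectator.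

Step 5
Reactants: 9 (R)-2,2-dimethyl-1,3-dioxolane-4-carbaldehyde
Product: 10 (4S)-4-ethynyl-2,2-dimethyl-1,3-dioxolane
Conditions: dimethyl (1-diazo-2-oxopropyl)phosphonate, K2CO3, MeOH, 0 °C to rt
Reagents that add atoms: dimethyl (1-diazo-2-oxopropyl)phosphonate, COP(=O)(OC)C(=[N+]=[N-])C(C)=O
Why: The Ohira–Bestmann variant of the Seyferth–Gilbert homologation converts the aldehyde into the terminal alkyne under mild carbonate conditions, and the dioxolane stereocentre (future C5) is carried over from the chiral pool.

Step 6
Reactants: 10 (4S)-4-ethynyl-2,2-dimethyl-1,3-dioxolane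
Product: 11 2-[(4S)-2,2-dimethyl-1,3-dioxolan-4-yl]-N,N-dimethylprop-2-enamide
Conditions: Pd(OAc)2 (1 mol %), 2-(diphenylphosphino)pyridine, CH3SO3H, Me2NH (2 M in THF), CO (30 bar), 70 °C
Reagents that add atoms: carbon monoxide, [C-]#[O+]; dimethylamine, CNC
Why: Palladium-catalysed hydroaminocarbonylation of a terminal alkyne, for which the pyridylphosphine/acid catalyst is known to give the branched (Markovnikov) 2-substituted acrylamide, installs C3 and its amide in one step without touching C5.

Step 7
Reactants: 11 2-[(4S)-2,2-dimethyl-1,3-dioxolan-4-yl]-N,N-dimethylprop-2-enamide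
Product: 13 2-[(4S)-2-(4-methoxyphenyl)-1,3-dioxolan-4-yl]-N,N-dimethylprop-2-enamide, via diol 12 (not isolated)
Conditions: AcOH/H2O (4:1), rt, evaporate; then 4-MeOC6H4CH(OMe)2, camphorsulfonic acid (5 mol %), CH2Cl2, rt
Reagents that add atoms: 4-methoxybenzaldehyde dimethyl acetal, COc1ccc(cc1)C(OC)OC
Why: Acid hydrolysis of the terminal acetonide and acid-catalysed acetalisation of diol 12 are ordinary acetal exchange steps that leave C5 untouched, the new acetal carbon being an inconsequential epimer mixture.

Step 8
Reactants: 13 2-[(4S)-2-(4-methoxyphenyl)-1,3-dioxolan-4-yl]-N,N-dimethylprop-2-enamide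
Product: 14 (3S)-4-hydroxy-3-[(4-methoxybenzyl)oxy]-N,N-dimethyl-2-methylenebutanamide
Conditions: PhBCl2 (2.5 equiv), Et3SiH (3 equiv), 4 Å molecular sieves, CH2Cl2, −78 °C; aq. NaHCO3
Reagents that add atoms: none
Why: In this regioselective reductive opening of a 4-methoxybenzylidene acetal the bulky boron Lewis acid binds the less hindered primary oxygen and the silane reduces the oxocarbenium ion left on the secondary oxygen, so that the PMB group ends on O–C5 and the primary alcohol is freed under conditions too mild to reduce the acrylamide.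

Step 9
Reactants: 14 (3S)-4-hydroxy-3-[(4-methoxybenzyl)oxy]-N,N-dimethyl-2-methylenebutanamide
Product: 15 (3S)-3-[(4-methoxybenzyl)oxy]-N,N-dimethyl-2-methylene-4-oxobutanamide
Conditions: Dess–Martin periodinane, NaHCO3, CH2Cl2, 0 °C; used crude at once
Reagents that add atoms: none
Why: Dess–Martin oxidation under buffered, base-free conditions should give the epimerisable α-alkoxy-β,γ-unsaturated aldehyde without loss of the C5 configuration, provided it is used at once.

Step 10
Reactants: 8 (5S)-3-(bromomethyl)-5-(2-methylbut-2-en-1-yl)furan-2(5H)-one; 15 (3S)-3-[(4-methoxybenzyl)oxy]-N,N-dimethyl-2-methylene-4-oxobutanamide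
Product: 16 (3S,4S)-4-hydroxy-3-[(4-methoxybenzyl)oxy]-N,N-dimethyl-2-methylene-4-[(2S,3S)-2-(2-methylbut-2-en-1-yl)-4-methylene-5-oxotetrahydrofuran-3-yl]butanamide (trans-lactone, C5/C6 syn)
Conditions: In powder (1.5 equiv), THF/H2O (1:1), rt
Reagents that add atoms: none
Why: In this Barbier-type indium allylation in water the allylindium adds through its γ-carbon C7 on the butenolide face anti to the C8 side chain (trans-lactone), the ring-locked E-type geometry and a chair transition state give the anti C7/C6 relation, and chelation of indium by the aldehyde oxygen and the PMB ether oxygen gives the syn C5/C6 relation, so that all three control elements are matched.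

Step 11
Reactants: 16 Barbier adduct; 17 angelic acid [(Z)-2-methylbut-2-enoic acid]
Product: 19 (1S,2S)-3-(dimethylcarbamoyl)-2-[(4-methoxybenzyl)oxy]-1-[(2S,3R)-2-(2-methylbut-2-en-1-yl)-4-methylene-5-oxotetrahydrofuran-3-yl]but-3-en-1-yl (Z)-2-methylbut-2-enoate, via mixed anhydride 18 (not isolated)
Conditions: 17, 2,4,6-trichlorobenzoyl chloride, Et3N, toluene, rt; then 16, toluene, 75 °C
Reagents that add atoms: none
Why: Yamaguchi-type mixed-anhydride esterification run without a nucleophilic catalyst is the usual way to acylate hindered alcohols with angelic acid without Z to E isomerisation, and it proceeds with retention at C6.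

Step 12
Reactants: 19 C6 angelate
Product: 20 side-chain epoxide of 19, (1S,2S)-3-(dimethylcarbamoyl)-1-{(2S,3R)-2-[(2,3-dimethyloxiran-2-yl)methyl]-4-methylene-5-oxotetrahydrofuran-3-yl}-2-[(4-methoxybenzyl)oxy]but-3-en-1-yl (Z)-2-methylbut-2-enoate
Conditions: mCPBA (1.1 equiv), NaHCO3, CH2Cl2, 0 °C
Reagents that add atoms: 3-chloroperbenzoic acid, O=C(OO)c1cccc(Cl)c1
Why: Prilezhaev epoxidation is selective for the only electron-rich alkene, the trisubstituted side-chain double bond, since the methylene lactone, acrylamide and angelate alkenes are deactivated by their carbonyl groups, and the epoxide stereochemistry is irrelevant.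

Step 13
Reactants: 20 side-chain epoxide
Product: 21 (1S,2S)-1-[(2S,3R)-2-(2-chloro-2-methyl-3-oxobutyl)-4-methylene-5-oxotetrahydrofuran-3-yl]-3-(dimethylcarbamoyl)-2-[(4-methoxybenzyl)oxy]but-3-en-1-yl (Z)-2-methylbut-2-enoate
Conditions: (COCl)2, DMSO, CH2Cl2, −78 °C; 20, −78 to −40 °C; Et3N, −78 to 0 °C
Reagents that add atoms: oxalyl chloride (chlorine source), O=C(Cl)C(=O)Cl
Why: In this oxidative epoxide opening with chlorodimethylsulfonium chloride the epoxide oxygen is sulfonium-activated, chloride opens it at the tertiary carbon C10, and triethylamine collapses the secondary alkoxysulfonium ion as in a Swern oxidation, which gives the tertiary α-chloro methyl ketone in one flask.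

Step 14
Reactants: 21 α-chloro ketone PMB ether
Product: 22 (1S,2S)-1-[(2S,3R)-2-(2-chloro-2-methyl-3-oxobutyl)-4-methylene-5-oxotetrahydrofuran-3-yl]-3-(dimethylcarbamoyl)-2-hydroxybut-3-en-1-yl (Z)-2-methylbut-2-enoate
Conditions: DDQ (1.3 equiv), CH2Cl2/pH 7 buffer (10:1), 0 °C to rt
Reagents that add atoms: none
Why: Oxidative cleavage of the PMB ether with DDQ under buffered conditions frees O–C5 without touching the chloride, the esters or the electron-poor alkenes, so that no benzylic ether or electron-rich arene is present when the cation is made.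

Step 15
Reactants: 22 α-chloro ketone alcohol
Product: 26 (5S,6S,7R,8S,10R)-6-angeloyloxy-5-hydroxy-1-oxo-3,10-epoxygermacra-2,4(15),11(13)-trien-12,8-olide (target), via siloxyallyl chloride 23 (not isolated), via aminal cycloadduct 24 (not isolated), via silyl ether 25 (not isolated)
Conditions: Et3SiOSO2CF3 (2.3 equiv), Et3N (2.2 equiv), CH2Cl2, −78 to 0 °C; then slow addition to AgOSO2CF3 (1.2 equiv), CH2Cl2, final 1 mM, −40 to 0 °C; then 1 M aq. HCl/THF, 0 °C
Reagents that add atoms: none
Why: Soft enolisation can only go toward the methyl group because C10 is fully substituted, AgOSO2CF3 abstracts the tertiary allylic chloride of 23, the amide oxygen adds to the tertiary terminus C10 of the 2-siloxyallyl cation, the enol silane carbon C2 adds to C3 of the resulting O-alkyl imidate (iminium) ion in a Mukaiyama–Mannich manner, and β-amino ketone 24 loses dimethylamine to give the conjugated furanone, after which dilute acid removes the C5 silyl ether. The closest known reaction types are the Fe2(CO)9-promoted (3+2) cyclocoupling of α,α'-dibromo ketones with N,N-dimethylcarboxamides, which gives 3(2H)-furanones with the ring oxygen on the more substituted carbon, and the silver-promoted ionisation of 2-siloxyallyl halides for cycloadditions, used here together and intramolecularly. The O to C10 bond forms by a 9-exo-trig capture of the cation (oxacycle O–C3–C4–C5–C6–C7–C8–C9–C10), and the C2 to C3 bond by a 5-(enolendo)-exo-trig closure that completes the furanone and with it the ten-membered carbocycle, a formally unfavourable mode that nevertheless operates in the known intermolecular furanone synthesis and is eased by the high electrophilicity of the imidate ion. C10 is the only new stereocentre: both C10 epimers of 22 converge on one planar cation, O-alkylation should be reversible, and the centres C5–C8 decide which imidate can close, the trans-lactone holding the two arms gauche and the 10R face (oxygen on C10 syn to oxygen on C8, C14 methyl turned outward) being expected to close with the least transannular strain. The step needs selectivity for the amide oxygen over ester, lactone and ether oxygens and over proton loss from the cation, which is secured because the lactone carbonyl cannot reach C10 for geometric reasons, ester oxygens are far weaker donors, O–C5 is masked in situ as a bulky silyl ether, no free base or nucleophilic solvent is present, and high dilution suppresses dimerisation. The released dimethylamine ends as its triflate salt and therefore cannot add to the α-methylene lactone.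

Compound list
1 | (S)-epichlorohydrin | ClC[C@@H]1CO1 | starting material
2 | but-2-en-2-ylmagnesium bromide (E/Z mixture) | CC=C(C)[Mg]Br | starting material
3 | (2S)-1-chloro-4-methylhex-4-en-2-ol | ClC[C@@H](O)CC(C)=CC | intermediate
4 | (2S)-2-(2-methylbut-2-en-1-yl)oxirane | C1[C@@H](O1)CC(C)=CC | intermediate
5 | (3S)-5-methylhepta-1,5-dien-3-ol | C=C[C@@H](O)CC(C)=CC | intermediate
6 | 2-(bromomethyl)acrylic acid | C=C(CBr)C(=O)O | starting material
7 | (3S)-5-methylhepta-1,5-dien-3-yl 2-(bromomethyl)acrylate | C=C(CBr)C(=O)O[C@H](C=C)CC(C)=CC | intermediate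
8 | (5S)-3-(bromomethyl)-5-(2-methylbut-2-en-1-yl)furan-2(5H)-one | O=C1O[C@@H](CC(C)=CC)C=C1CBr | intermediate
9 | (R)-2,2-dimethyl-1,3-dioxolane-4-carbaldehyde | CC1(C)OC[C@@H](O1)C=O | starting material
10 | (4S)-4-ethynyl-2,2-dimethyl-1,3-dioxolane | CC1(C)OC[C@@H](O1)C#C | intermediate
11 | 2-[(4S)-2,2-dimethyl-1,3-dioxolan-4-yl]-N,N-dimethylprop-2-enamide | CC1(C)OC[C@@H](O1)C(=C)C(=O)N(C)C | intermediate
12 | (3S)-3,4-dihydroxy-N,N-dimethyl-2-methylenebutanamide | OC[C@@H](O)C(=C)C(=O)N(C)C | intermediate
13 | 2-[(4S)-2-(4-methoxyphenyl)-1,3-dioxolan-4-yl]-N,N-dimethylprop-2-enamide (acetal epimers) | COc1ccc(cc1)C1OC[C@@H](O1)C(=C)C(=O)N(C)C | intermediate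
14 | (3S)-4-hydroxy-3-[(4-methoxybenzyl)oxy]-N,N-dimethyl-2-methylenebutanamide | OC[C@@H](OCc1ccc(OC)cc1)C(=C)C(=O)N(C)C | intermediate
15 | (3S)-3-[(4-methoxybenzyl)oxy]-N,N-dimethyl-2-methylene-4-oxobutanamide | O=C[C@@H](OCc1ccc(OC)cc1)C(=C)C(=O)N(C)C | intermediate
16 | Barbier adduct, free C6–OH, C5–OPMB, (5S,6S,7S,8S) | C=C1C(=O)O[C@@H](CC(C)=CC)[C@@H]1[C@H](O)[C@@H](OCc2ccc(OC)cc2)C(=C)C(=O)N(C)C | intermediate
17 | angelic acid | C/C=C(/C)C(=O)O | starting material
18 | angelic 2,4,6-trichlorobenzoic anhydride | C/C=C(/C)C(=O)OC(=O)c1c(Cl)cc(Cl)cc1Cl | intermediate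
19 | C6 angelate of 16, (5S,6S,7R,8S) | C=C1C(=O)O[C@@H](CC(C)=CC)[C@@H]1[C@H](OC(=O)/C(C)=C\C)[C@@H](OCc2ccc(OC)cc2)C(=C)C(=O)N(C)C | intermediate
20 | side-chain C1–C10 epoxide of 19, (5S,6S,7R,8S), epoxide epimers | C=C1C(=O)O[C@@H](CC2(C)OC2C)[C@@H]1[C@H](OC(=O)/C(C)=C\C)[C@@H](OCc2ccc(OC)cc2)C(=C)C(=O)N(C)C | intermediate
21 | tertiary α-chloro methyl ketone, C5–OPMB, (5S,6S,7R,8S), C10 epimers | C=C1C(=O)O[C@@H](CC(C)(Cl)C(C)=O)[C@@H]1[C@H](OC(=O)/C(C)=C\C)[C@@H](OCc2ccc(OC)cc2)C(=C)C(=O)N(C)C | intermediate
22 | tertiary α-chloro methyl ketone, free C5–OH, (5S,6S,7R,8S), C10 epimers | C=C1C(=O)O[C@@H](CC(C)(Cl)C(C)=O)[C@@H]1[C@H](OC(=O)/C(C)=C\C)[C@@H](O)C(=C)C(=O)N(C)C | intermediate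
23 | 2-(triethylsiloxy)allyl chloride with C5–OSiEt3 | C=C1C(=O)O[C@@H](CC(C)(Cl)C(=C)O[Si](CC)(CC)CC)[C@@H]1[C@H](OC(=O)/C(C)=C\C)[C@@H](O[Si](CC)(CC)CC)C(=C)C(=O)N(C)C | intermediate
24 | bicyclic aminal cycloadduct (3-dimethylamino-2,3-dihydrofuranone), C5–OSiEt3, (5S,6S,7R,8S,10R) | C=C1C(=O)O[C@H]2C[C@@]3(C)OC(CC3=O)(N(C)C)C(=C)[C@H](O[Si](CC)(CC)CC)[C@@H](OC(=O)/C(C)=C\C)[C@H]12 | intermediate
25 | C5 triethylsilyl ether of the target | C=C1C(=O)O[C@H]2C[C@@]3(C)OC(=CC3=O)C(=C)[C@H](O[Si](CC)(CC)CC)[C@@H](OC(=O)/C(C)=C\C)[C@H]12 | intermediate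
26 | CNP0120053.1, (5S,6S,7R,8S,10R)-6-angeloyloxy-5-hydroxy-1-oxo-3,10-epoxygermacra-2,4(15),11(13)-trien-12,8-olide | C=C1C(=O)O[C@H]2C[C@@]3(C)OC(=CC3=O)C(=C)[C@H](O)[C@@H](OC(=O)/C(C)=C\C)[C@H]12 | target

Total step count: 15. Longest linear sequence: 11 steps (9 to 26, steps 5–15).

Steps most likely to fail

1. Step 15.
- What may go wrong: proton loss from the cation (giving a siloxydiene), capture by a nearer oxygen, or oligomerisation may outrun the nine-membered ring closure. The closure of a medium ring is the untested element of this step. Attack may also occur on the wrong face of C10.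
- Fallback: furanone formation is separated from ring closure, setting out from 8.
- Indium Barbier reaction of 8 with aqueous 2,2-dimethoxyacetaldehyde should give the C6 carbinol acetal F1 under pure reagent control.
- Angeloylation as in step 11 gives the angelate acetal F2, epoxidation as in step 12 gives the epoxide F3, and oxidative chlorination as in step 13 gives the α-chloro ketone F4.
- The cyclocoupling is then run in its documented intermolecular format, with an excess of 2-bromo-N,N-dimethylacrylamide as the trap (Et3SiOSO2CF3/Et3N, then AgOSO2CF3). This gives the 5-(1-bromovinyl)furanone F5, whose C10 epimers would have to be separated by chromatography.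
- Aqueous trifluoroacetic acid frees the C5 aldehyde F6.
- An intramolecular Nozaki–Hiyama–Kishi reaction (CrCl2, catalytic NiCl2, DMSO/THF, high dilution) closes the ten-membered ring at C4–C5. It comes back to the route at 26, with C5 set by the ring.

2. Step 10.
- What may go wrong: the α-alkoxy-β,γ-unsaturated aldehyde may epimerise before it reacts. Facial selectivity at C6 may be incomplete if chelation in water is weak. The indium alkoxide may start lactone migration.
- Fallback: the sequence is made stereoconvergent at C6 by moving the stereodefining event into the esterification, setting out from the same coupling of 8 and 15.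
- The unwanted C6 epimer F7 is separated and esterified with 17 under Mitsunobu conditions (PPh3, diisopropyl azodicarboxylate, toluene, 0 °C). This installs the angelate with inversion at C6 and comes back to the route at 19.

3. Step 11.
- What may go wrong: prolonged heating with amine base may cause Z to E isomerisation of the angeloyl unit. It may also cause migration of the lactone to O–C6, or attack of the C6 hydroxyl on the amide carbonyl.
- Fallback: the Z-alkene is built on the ester instead of transferring it, setting out from 16.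
- Carbodiimide acylation at 0 °C with 2-[bis(2,2,2-trifluoroethoxy)phosphoryl]propanoic acid gives the phosphonopropionate ester F8.
- A Still–Gennari olefination (KN(SiMe3)2, 18-crown-6, acetaldehyde, THF, −78 °C) gives the angelate and comes back to the route at 19.

Further compounds
F1 | step 15 | (4S,5S)-4-[(1S)-1-hydroxy-2,2-dimethoxyethyl]-5-(2-methylbut-2-en-1-yl)-3-methylenedihydrofuran-2(3H)-one | C=C1C(=O)O[C@@H](CC(C)=CC)[C@@H]1[C@H](O)C(OC)OC
F2 | step 15 | C6 angelate of F1, (6S,7R,8S) | C=C1C(=O)O[C@@H](CC(C)=CC)[C@@H]1[C@H](OC(=O)/C(C)=C\C)C(OC)OC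
F3 | step 15 | side-chain epoxide of F2 (epoxide epimers) | C=C1C(=O)O[C@@H](CC2(C)OC2C)[C@@H]1[C@H](OC(=O)/C(C)=C\C)C(OC)OC
F4 | step 15 | tertiary α-chloro methyl ketone from F3 (C10 epimers) | C=C1C(=O)O[C@@H](CC(C)(Cl)C(C)=O)[C@@H]1[C@H](OC(=O)/C(C)=C\C)C(OC)OC
F5 | step 15 | (10R)-2-methyl-5-(1-bromovinyl)furan-3(2H)-one linked through C9 to the lactone, C5 dimethyl acetal | C=C1C(=O)O[C@@H](C[C@@]2(C)OC(=CC2=O)C(Br)=C)[C@@H]1[C@H](OC(=O)/C(C)=C\C)C(OC)OC
F6 | step 15 | C5 aldehyde from F5 | C=C1C(=O)O[C@@H](C[C@@]2(C)OC(=CC2=O)C(Br)=C)[C@@H]1[C@H](OC(=O)/C(C)=C\C)C=O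
F7 | step 10 | C6 epimer of 16, (5S,6R,7S,8S) | C=C1C(=O)O[C@@H](CC(C)=CC)[C@@H]1[C@@H](O)[C@@H](OCc2ccc(OC)cc2)C(=C)C(=O)N(C)C
F8 | step 11 | C6 2-[bis(2,2,2-trifluoroethoxy)phosphoryl]propanoate of 16 | C=C1C(=O)O[C@@H](CC(C)=CC)[C@@H]1[C@H](OC(=O)C(C)P(=O)(OCC(F)(F)F)OCC(F)(F)F)[C@@H](OCc2ccc(OC)cc2)C(=C)C(=O)N(C)C
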